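Readings and results are calculated on assumed constants.

I choose violet over amber, and what I watch while repeating either is how fast the rate dies, not how fast it starts.

common to all: partner 0.111 M; free catalyst 3.7 mM

| charge | starting material | temperature | remark | time |
|---|---|---|---|---|
| north-west | 0.027 M (fed, over 30 min) | −30 °C | run made earlier |  |
| south-east | 0.066 M (fed, over 30 min) | −8 °C | run made earlier |  |
| amber | 0.074 M (fed, over 30 min) |  | at −40 °C until 30 min, from then on at 0 °C | 5.0 h |
| violet | 0.040 M (fed, over 30 min) |  | at −40 °C throughout | 15 h |

- north-west (time / min: target / %, starting material / %): 8.00: 0.7, 13.8; 15.0: 5.1, 20.6; 25.0: 12.0, 29.4; 50.0: 34.5, 19.9; 90.0: 52.6, 15.1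
- south-east (time / min: target / %, starting material / %): 2.50: 0.3, 2.8; 5.00: 2.3, 3.2; 8.00: 4.9, 4.5; 15.0: 10.8, 9.5; 30.0: 18.6, 28.1

(each reading ± 0.5 percentage points)

- percentages count the whole charge, also what has not yet gone in

- which of the two ends with the higher amount of target, in percent of the starting material charged ("neither" if they lie within 2 percentage points) (amber / violet / neither)
- target at the end, in percent of the starting material charged, amber
- target at the end, in percent of the starting material charged, violet

I call the pool what has been fed and is not yet target, and the specific rate the gain of target per minute divided by the mean pool of a window. In the north-west run it reads 0.0132 min⁻¹ from 25.0 min to 50.0 min, then 0.00802 min⁻¹ up to 90.0 min, down by a factor 1.65. In the south-east run it reads 0.0276 min⁻¹ from 8.00 min to 15.0 min, then 0.00862 min⁻¹ up to 30.0 min, down by a factor 3.20. These are readings and carry their scatter. I take each fall as exponential, which gives decay constants of 0.0152 min⁻¹ north-west and 0.106 min⁻¹ south-east. Run back to time zero, the starting specific rates are 0.0233 min⁻¹ and 0.0935 min⁻¹. So by this reckoning the south-east run, which differs from the north-west run in charge as well as in temperature, starts a factor 4.01 faster and decays a factor 6.97 faster.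

For a pool drained at such an exponentially dying specific rate with no other way out, the rate sums to its start over its decay constant, and the pool left after several lifetimes is e to the minus that ratio. The ratio is 1.53 north-west and 0.883 south-east. Taking its logarithm as straight in temperature, I get for violet at −40 °C the catalyst budget, starting specific rate over decay constant, of 1.96. Violet's reckoned lifetime of 158 min is shorter than its 15 h, so my reckoning, ignoring the feed, gives 85.9%. Amber at 0 °C gets a budget of 0.723, and ignoring its cold feed I reckon 51.5%. I carry these budgets across charges as shares of the pool.

The forecast also names violet, with 82% for violet and 55% for amber, reading the fall as “product inhibition or catalyst death”. My reckoning differs from it: higher on violet and lower on amber.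

Violet ends at 75.3% and amber at 58.4%.

    starting material + free catalyst ⇌ free catalyst + intermediate (K = 1.10, k = 28.0 M⁻¹ min⁻¹, Ea = 47.0 kJ mol⁻¹, ΔH = 37.0 kJ mol⁻¹)
    partner + free catalyst + intermediate → free catalyst + target (k = 36.0 M⁻² min⁻¹, Ea = 37.0 kJ mol⁻¹)
    partner + free catalyst → spent catalyst (k = 0.0420 M⁻¹ min⁻¹, Ea = 52.0 kJ mol⁻¹)
    (constants at −40 °C)

In violet, free catalyst stands at 4.17% of its charge after 15.0 h. Read as a budget, violet's end is 1.40, less than my 1.96. Held at that budget, the neighbouring flask, like violet but with 0.16 M of starting material, asks for 0.121 M of target against 0.111 M of partner charged. That neighbour ends with target at 61.9% of its charged starting material, with 8.6% of its partner left.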